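## The problem

The target is a bisabolane-type sesquiterpenoid on a single carbocycle. Positions are numbered as follows and this numbering is used throughout, also for open-chain and carveol-type intermediates: C1 ring ketone, C2 quaternary epoxide carbon with a methyl group, C3 epoxide CH, C4 methylene, C5 the carbon bearing the side chain, C6 the carbon bearing the 3-methylbutanoate. The side chain is C7 (with an exocyclic methylene), C8 (ketone), C9=C10 (E) and C11 (tertiary hydroperoxide with two methyl groups).

The four ring stereocentres C2, C3, C5 and C6 are all S. The epoxide is cis to the C5 substituent and the C6 ester is trans to it. C5 can be bought in a monoterpene and controls C6 readily, because an enolate across C1/C6 is attacked anti to its neighbour. It works against the epoxide, because conjugate epoxidation of the corresponding 2-methylcyclohexenone is expected to deliver oxygen trans to C5. The epoxide therefore has to be made by an indirect, stereospecific route.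

The hydroperoxide does not tolerate reducing agents, strong bases or most organometallic reagents. The cross-conjugated dienone is a double Michael acceptor, the α-acyloxy ketone epimerises and eliminates under base, and the epoxy ketone can fragment through its enolate. These groups must come late and be made under near-neutral conditions.

The feature that opens the key step is the C1–C2 bond. C1 is a carbonyl carbon and C2 an oxygen-bearing quaternary carbon with a methyl group, a tertiary acyloin. The ring can thus be closed between an aldehyde carbon (C1) and a methyl ketone carbon (C2) by umpolung of the aldehyde. The rest of the ring, C3 to C6 with the C3 oxygen and a three-carbon branch on C5, is what oxidative opening of a carveol provides.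

## Retrosynthesis

**Hydroperoxide and C9=C10.** The target 26 is traced to its peroxyketal 25, so that the O–O–H proton appears only in the last, weakly acidic step. In 25 the C9=C10 double bond is cut by cross-metathesis into vinyl ketone 21 and peroxy olefin 24, which comes in two steps from 2-methylbut-3-en-2-ol 22 through hydroperoxide 23. The neighbouring cut at C8–C9 would need an alkenyl metal that carries the peroxide, whereas metathesis keeps the peroxide away from carbanions. The forward reaction needs a ruthenium carbene that tolerates a dialkyl peroxide and a hindered allylic carbon. It must also engage only the vinyl ketone end of 21 and give the E-alkene.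

**C8–C9 and the oxidation level of C8.** C8 is the methyl carbon of an isopropenyl group. Dienone 21 is therefore taken back through dienol 20 to enal 18 and vinylmagnesium bromide 19, and 18 through allylic alcohol 17 to the isopropenyl ester 16. The alternative cut at C7–C8 would discard the three-carbon branch that the terpene supplies and rebuild it from an acetyl group. The precursor 16 has no side-chain functionality. The forward sequence needs an allylic oxidation that prefers the methyl group over the C5 methine, and a vinyl addition that finds the aldehyde in the presence of a hindered ring ketone and an ester.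

**C6–O.** Ester 16 is cut at the acyl–oxygen bond into hydroxy ketone 14 and 3-methylbutanoyl chloride 15. The C6–O bond of 14 is cut back to epoxy ketone 12, through its enolate 13. This is placed before the side chain because a ketone enolate cannot coexist with the dienone. C6 is the only enolisable position, since C2 is quaternary, and C5 is expected to send the oxidant to the opposite face, which is the trans relationship required.

**Epoxide.** The C3–O bond of the epoxide in 12 is cut to give trans-diol 10, activated in the forward sense as mesylate 11. Diol 10 is the desilylated form of ketol 9. Direct epoxidation of an enone would give the wrong face. A displacement at C3 by the C2 oxygen instead fixes the epoxide on the face of the C2 hydroxyl with inversion at C3. The forward reaction therefore needs the C2 hydroxyl on the face of the C5 substituent and the C3 oxygen on the opposite face.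

**C1–C2 (key step).** Ketol 9 is cut between C1 and C2 into keto-aldehyde 8. This is the only ring bond that joins two carbonyl-derived carbons, so it is the only one open to a benzoin-type closure. It removes the ring and the C2 stereocentre in one stroke and leaves an acyclic chain with two stereocentres. The forward reaction must make the aldehyde the donor and the ketone the acceptor, close the six-membered ring, and set C2 with hydroxyl trans to the C3 silyloxy group.

**Opening of the terpene ring.** Keto-aldehyde 8 is the product of oxidative cleavage, through diol 7, of the ring double bond of a trans-carveol. In the forward direction the alcohol 4 is first epoxidised under hydroxyl direction to 5 and then silylated to 6. The bond broken is between the same two carbons that the key step rejoins, so the sequence transposes oxygen from an alkene to an acyloin without changing the skeleton. A neighbouring option would open a limonene-type ring without the C3 oxygen and add it later next to the methyl ketone. That would require a regioselective enol derivative, a reagent-controlled oxidation and protection of the aldehyde. With carveol the C3 oxygen is in place from the start. The tert-butyldimethylsilyl group is chosen over triethylsilyl because it has to survive periodic acid.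

**C3 configuration.** trans-Carveol 4 is taken back through its 4-nitrobenzoate 3 to cis-carveol 2, the 1,2-reduction product of (S)-carvone 1. The reduction gives the cis alcohol, so one inversion is needed to put the C3 oxygen trans to C5. Compound 1 supplies C5 in the correct absolute configuration together with all ten ring and branch carbons.

## Roads not taken

**Alternative 1:** The cut is at both bonds to C8 (C7–C8 and C8–C9), with the carbonyl carbon coming from carbon monoxide A3. In the forward step the C7 enol triflate A1, A3 and the (E)-alkenylstannane A2 carrying the peroxyketal couple under Pd(PPh3)4 (zerovalent palladium) with LiCl. The product A4 is the same compound as 25.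

- Merits: it forms two carbon–carbon bonds and the complete peroxy side chain in one operation. It avoids the allylic oxidation, the organomagnesium addition to a polyfunctional enal and the exposure of a peroxide to ruthenium.
- Weak points: A1 can only be reached by strong-base enolisation toward the C7 methyl side and O-triflation. In that molecule the most acidic hydrogen is C6–H (α to the ring ketone and geminal to the ester), and deprotonation at C5 would expel the C6 carboxylate by β-elimination. Direct coupling without carbon monoxide insertion is a known competitor. A2 needs a hydrostannylation of an alkynyl peroxide.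
- Comparison: for the side chain this road is shorter than steps 12 to 15, 18 and 19. Against that, the chosen plan keeps every side-chain step neutral or weakly acidic and needs no enolate next to the acyloxy ketone. Alternative 1 is also an end-game only. It leaves the cis-epoxide unsolved, which is the problem the benzoin closure addresses, and it could in principle be grafted onto 16.

**Alternative 2:** A temporary lactone is formed and later destroyed. The acid A5 (carboxyl on C5, C2=C3 alkene, silyl ethers on the C1 and C6 oxygens) is treated with an iodonium source. The carboxylate adds to C3 and iodine to C2, giving the bridged iodolactone A6. After lactone opening the C3 oxygen displaces iodide to close the epoxide.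

- Merits: the tether can reach C3 only on the face of C5, and iodine adds anti, so the cis-epoxide follows from geometry. In this respect it is more secure than the chosen plan, which depends on diastereoselection at C2.
- Weak points: Markovnikov opening of the iodonium ion at the methyl-bearing C2 would give the isomeric bicyclo[2.2.2] lactone. A5 already needs three ring stereocentres and two different silyl groups. C1 arrives at the alcohol level and must be re-oxidised. The C5 carboxyl carbon must be turned into the fully substituted alkene carbon C7, passing through carbonyl intermediates that have the C6 oxygen in the β-position.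
- Comparison: the chosen plan also converts the C2/C3 relationship into the epoxide stereospecifically. It sets against the geometric certainty of the lactone the fact that ring, C5 configuration, C3 oxygen and the three-carbon branch all come from 1 in six steps, with C1 formed directly as the ketone.

**Alternative 3:** The ring is cut at C4–C5 and C1–C6. Isoprene A7 and the acyloxyacrylimide A8 combine under the Cu(SbF6)2 complex of 2,2'-isopropylidenebis(4-tert-butyl-2-oxazoline) (divalent copper) to give cyclohexene A9.

- Merits: the catalytic step sets C5 and C6 trans with the ester already in place, from very simple materials and without the chiral pool. In this it is better than the chosen plan, which needs two steps for C6 and takes C5 from a terpene.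
- Weak points: C1 arrives as a methylene group and must be oxidised next to the acyloxy carbon, in competition with C4 and the methyl group. The cis-epoxide remains unsolved, because conjugate epoxidation after C1 oxidation would again deliver oxygen trans to C5. The imide carbon must become C7 while the C6 ester sits β to that carbonyl, so every basic step risks elimination. A β-acyloxy acrylimide is also a sluggish dienophile toward an unactivated diene.
- Comparison: the chosen plan sets against the elegance of the cycloaddition the fact that after its key step every ring oxygen is at the right carbon and oxidation level, and that the C5 branch already contains C7, C8 and the methylene carbon.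

Key step: step 7

Remark on the chemistry: the aminoindanol-derived triazolium salt is used as the enantiomer whose facial preference at the ketone agrees with the chair bias of the substrate.

## Steps

Step 1
Reactants: 1 (S)-(+)-carvone
Product: 2 (1S,5S)-2-methyl-5-(prop-1-en-2-yl)cyclohex-2-en-1-ol (cis-carveol)
Conditions: NaBH4, CeCl3·7H2O, MeOH, −20 °C
Reagents that add atoms: none
Why: Luche 1,2-reduction of the enone; hydride should add axially to the conformer with equatorial isopropenyl, so the new carbinol centre (C3) carries its hydroxyl cis to the C5 substituent.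

Step 2
Reactants: 2 cis-carveol
Product: 3 (1R,5S)-2-methyl-5-(prop-1-en-2-yl)cyclohex-2-en-1-yl 4-nitrobenzoate
Conditions: 4-nitrobenzoic acid, PPh3, DIAD, THF, 0 °C to rt
Reagents that add atoms: 4-nitrobenzoic acid, O=C(O)c1ccc(cc1)[N+](=O)[O-]
Why: Mitsunobu reaction; SN2 displacement of the oxyphosphonium group by the acidic carboxylate should invert C3 and place the oxygen trans to C5, and the acidic pronucleophile favours direct over allylically transposed substitution.

Step 3
Reactants: 3 trans-carveyl 4-nitrobenzoate
Product: 4 (1R,5S)-2-methyl-5-(prop-1-en-2-yl)cyclohex-2-en-1-ol (trans-carveol)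
Conditions: K2CO3 (cat.), MeOH, rt
Reagents that add atoms: none
Why: Base-catalysed transesterification cleaves the acyl–oxygen bond only, so the configuration at C3 is retained.

Step 4
Reactants: 4 trans-carveol
Product: 5 (1R,2R,4R,6S)-1-methyl-4-(prop-1-en-2-yl)-7-oxabicyclo[4.1.0]heptan-2-ol (epoxide syn to the hydroxyl)
Conditions: VO(acac)2 (3 mol%), tBuOOH, CH2Cl2, 0 °C to rt
Reagents that add atoms: tert-butyl hydroperoxide, CC(C)(C)OO
Why: Hydroxyl-directed vanadium-catalysed epoxidation delivers oxygen only to the allylic alkene, syn to the pseudo-axial hydroxyl, and leaves the isopropenyl group untouched; the two new epoxide centres are temporary and disappear in step 6.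

Step 5
Reactants: 5 epoxy alcohol
Product: 6 tert-butyldimethyl{[(1S,2R,4S,6S)-1-methyl-4-(prop-1-en-2-yl)-7-oxabicyclo[4.1.0]heptan-2-yl]oxy}silane
Conditions: TBSCl, imidazole, DMAP (cat.), DMF, rt
Reagents that add atoms: tert-butyldimethylsilyl chloride, CC(C)(C)[Si](C)(C)Cl
Why: Standard silylation of a secondary alcohol; the tert-butyldimethylsilyl ether is chosen because it should survive periodic acid in step 6 and amine base in step 7 and can be removed by fluoride next to a tertiary alcohol.

Step 6
Reactants: 6 silyl-protected epoxide
Product: 8 (3R,5R)-5-[(tert-butyldimethylsilyl)oxy]-6-oxo-3-(prop-1-en-2-yl)heptanal, via trans-diol 7 (not isolated)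
Conditions: H5IO6, THF/H2O, 0 °C to rt
Reagents that add atoms: water, O
Why: Periodic acid hydrolyses the trisubstituted epoxide and cleaves the resulting glycol in one pot (Malaprade-type cleavage, known for terpene epoxides), giving the aldehyde from the CH terminus (C1) and the methyl ketone from the methyl-bearing carbon (C2). C3 and C5 are not touched, and the silyl ether prevents a second glycol cleavage at C2–C3.

Step 7
Reactants: 8 keto-aldehyde
Product: 9 (2S,3R,5R)-3-[(tert-butyldimethylsilyl)oxy]-2-hydroxy-2-methyl-5-(prop-1-en-2-yl)cyclohexan-1-one
Conditions: cis-2-(pentafluorophenyl)-5a,10b-dihydro-4H,6H-indeno[2,1-b][1,2,4]triazolo[4,3-d][1,4]oxazin-2-ium tetrafluoroborate (15 mol%, the matched enantiomer), Et3N (15 mol%), toluene (0.05 M), rt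
Reagents that add atoms: none
Why: The carbene released from the triazolium salt by Et3N adds to the aldehyde of 8, and proton transfer gives the Breslow enaminol, an acyl anion equivalent that attacks the methyl ketone carbon to form the C1–C2 bond; collapse of the adduct expels the carbene and leaves tertiary ketol 9. The closest known reaction type is the N-heterocyclic-carbene-catalysed intramolecular crossed aldehyde–ketone benzoin cyclisation, established for six-membered ketols with aminoindanol-derived triazolium salts. The ring closes in the 6-exo-trig mode. The only new stereocentre is C2: in the chair transition state the C5 isopropenyl group is equatorial and the C3 silyloxy group therefore axial, and the ketone places its methyl group equatorial and its oxygen axial, anti to the C3–O bond and within reach of the enol O–H, so the hydroxyl should end up trans to the silyloxy group; the catalyst antipode is chosen so that its facial preference agrees with this bias. Chemoselectivity between the two carbonyl groups is inherent, because only the aldehyde can form the Breslow intermediate and the ketone serves solely as acceptor, and moderate dilution suppresses intermolecular aldehyde–aldehyde coupling. The weak amine base and the catalytic loading are meant to keep the C3 stereocentre from epimerising and the two enolisable carbonyls from aldol closure.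

Step 8
Reactants: 9 silyl-protected ketol
Product: 10 (2S,3R,5R)-2,3-dihydroxy-2-methyl-5-(prop-1-en-2-yl)cyclohexan-1-one
Conditions: HF·pyridine, pyridine/THF, 0 °C to rt
Reagents that add atoms: none
Why: Fluoride-mediated desilylation under buffered, non-basic conditions, which avoids alkoxide-driven α-ketol rearrangement; no stereocentre is affected.

Step 9
Reactants: 10 trans-diol
Product: 12 (1S,4R,6S)-1-methyl-4-(prop-1-en-2-yl)-7-oxabicyclo[4.1.0]heptan-2-one, via C3 mesylate 11 (not isolated)
Conditions: MsCl, Et3N, CH2Cl2, −20 °C; then DBU, 0 °C to rt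
Reagents that add atoms: none
Why: The secondary C3 hydroxyl is sulfonylated in preference to the hindered tertiary one, and the C2 alkoxide then closes the epoxide by intramolecular SN2 displacement with inversion at C3. Oxygen and mesylate are trans-diaxial in the chair with equatorial isopropenyl, so the epoxide should form on the face of the C5 substituent. C2 carries no hydrogen, so elimination toward the ketone is not possible.

Step 10
Reactants: 12 cis-epoxy ketone
Product: 14 (1S,3S,4S,6S)-3-hydroxy-1-methyl-4-(prop-1-en-2-yl)-7-oxabicyclo[4.1.0]heptan-2-one, via sodium enolate 13 (not isolated)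
Conditions: NaN(SiMe3)2, THF, −78 °C; then 2-(benzenesulfonyl)-3-phenyloxaziridine, −78 °C; NH4Cl
Reagents that add atoms: 2-(benzenesulfonyl)-3-phenyloxaziridine, O=S(=O)(c1ccccc1)N1OC1c1ccccc1
Why: Enolate oxidation with a Davis oxaziridine; C6 is the only enolisable position, and the oxidant should approach anti to the adjacent C5 isopropenyl group, giving the C6 hydroxyl trans to it. The sodium counter-ion and low temperature limit addition to the sulfonimine by-product and opening of the epoxide by the enolate.

Step 11
Reactants: 14 hydroxy ketone; 15 3-methylbutanoyl chloride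
Product: 16 (1S,3S,4S,6S)-1-methyl-2-oxo-4-(prop-1-en-2-yl)-7-oxabicyclo[4.1.0]heptan-3-yl 3-methylbutanoate
Conditions: pyridine, DMAP (cat.), CH2Cl2, 0 °C
Reagents that add atoms: none
Why: DMAP-catalysed acylation of the secondary alcohol; the C–O bond at C6 is untouched, and the mild base should not epimerise the α-acyloxy ketone.

Step 12
Reactants: 16 isopropenyl ester
Product: 17 (1S,3S,4S,6S)-4-(3-hydroxyprop-1-en-2-yl)-1-methyl-2-oxo-7-oxabicyclo[4.1.0]heptan-3-yl 3-methylbutanoate
Conditions: SeO2 (0.5 equiv), tBuOOH, salicylic acid (cat.), CH2Cl2, rt
Reagents that add atoms: selenium dioxide, O=[Se]=O; tert-butyl hydroperoxide, CC(C)(C)OO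
Why: Allylic oxidation by ene reaction and [2,3]-sigmatropic shift; on a 1,1-disubstituted alkene the methyl group is oxidised in preference to the ring methine, as known for isopropenyl terpenoids. Any enal formed by over-oxidation converges in step 13.

Step 13
Reactants: 17 allylic alcohol
Product: 18 (1S,3S,4S,6S)-1-methyl-2-oxo-4-(3-oxoprop-1-en-2-yl)-7-oxabicyclo[4.1.0]heptan-3-yl 3-methylbutanoate
Conditions: MnO2, CH2Cl2, rt
Reagents that add atoms: none
Why: Manganese dioxide oxidises the primary allylic alcohol to the enal under neutral conditions without affecting the epoxide, ketone or ester.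

Step 14
Reactants: 18 enal; 19 vinylmagnesium bromide
Product: 20 (1S,3S,4S,6S)-4-(3-hydroxypenta-1,4-dien-2-yl)-1-methyl-2-oxo-7-oxabicyclo[4.1.0]heptan-3-yl 3-methylbutanoate (both carbinol epimers)
Conditions: 19 (1.05 equiv), THF, −78 °C; NH4Cl
Reagents that add atoms: none
Why: Grignard 1,2-addition to the unhindered aldehyde; the ring ketone is flanked by a quaternary epoxide carbon and an acyloxy-bearing methine, and the ester is slow at this temperature, so the aldehyde should react first. The new carbinol centre forms as a mixture, which is irrelevant because it is oxidised in step 15.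

Step 15
Reactants: 20 dienol
Product: 21 (1S,3S,4S,6S)-1-methyl-2-oxo-4-(3-oxopenta-1,4-dien-2-yl)-7-oxabicyclo[4.1.0]heptan-3-yl 3-methylbutanoate
Conditions: MnO2, CH2Cl2, rt
Reagents that add atoms: none
Why: Oxidation of a doubly allylic alcohol by manganese dioxide; the neutral conditions and work-up by filtration suit the Michael-sensitive divinyl ketone, which is used directly.

Step 16
Reactants: 22 2-methylbut-3-en-2-ol
Product: 23 2-hydroperoxy-2-methylbut-3-ene
Conditions: H2O2 (50% aq.), H2SO4 (cat.), 0 °C
Reagents that add atoms: hydrogen peroxide, OO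
Why: Acid-catalysed perhydrolysis of a tertiary alcohol; the dimethylallyl cation should be captured by hydrogen peroxide at its tertiary terminus under kinetic control at low temperature and short reaction time.

Step 17
Reactants: 23 allylic hydroperoxide
Product: 24 3-[(2-methoxypropan-2-yl)peroxy]-3-methylbut-1-ene
Conditions: 2-methoxypropene, PPTS (cat.), CH2Cl2, 0 °C
Reagents that add atoms: 2-methoxypropene, COC(C)=C
Why: Acid-catalysed addition of the hydroperoxide to the enol ether gives a peroxyketal; this masks the O–O–H proton, which would otherwise destroy the ruthenium carbene in step 18, and it is removable with dilute acid.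

Step 18
Reactants: 21 dienone; 24 peroxy olefin
Product: 25 (1S,3S,4S,6S)-4-{(4E)-6-[(2-methoxypropan-2-yl)peroxy]-6-methyl-3-oxohepta-1,4-dien-2-yl}-1-methyl-2-oxo-7-oxabicyclo[4.1.0]heptan-3-yl 3-methylbutanoate
Conditions: 24 (4 equiv), RuCl2(H2IMes)(=CH-C6H4-2-OiPr) (second-generation Hoveyda–Grubbs catalyst, 10 mol%), CH2Cl2, 40 °C
Reagents that add atoms: none
Why: Olefin cross-metathesis between an electron-poor vinyl ketone and a hindered tertiary allylic olefin; neither partner homodimerises readily, so the cross product is favoured, and the conjugated product should form as the E-isomer. The 1,1-disubstituted enone alkene at C7 is too hindered to take part, and dialkyl peroxides are tolerated by ruthenium carbenes.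

Step 19
Reactants: 25 peroxyketal
Product: 26 (1S,3S,4S,6S)-4-[(4E)-6-hydroperoxy-6-methyl-3-oxohepta-1,4-dien-2-yl]-1-methyl-2-oxo-7-oxabicyclo[4.1.0]heptan-3-yl 3-methylbutanoate (target)
Conditions: AcOH/THF/H2O, rt
Reagents that add atoms: none
Why: Mild acid hydrolysis of the peroxyketal releases the hydroperoxide; the epoxy ketone, ester and dienone should be stable to dilute acetic acid, and no stereocentre is involved.

## Compound list

1 | (S)-(+)-carvone, (5S)-2-methyl-5-(prop-1-en-2-yl)cyclohex-2-en-1-one | C=C(C)[C@H]1CC=C(C)C(=O)C1 | starting material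
2 | (1S,5S)-2-methyl-5-(prop-1-en-2-yl)cyclohex-2-en-1-ol (cis-carveol) | C=C(C)[C@H]1CC=C(C)[C@@H](O)C1 | intermediate
3 | (1R,5S)-2-methyl-5-(prop-1-en-2-yl)cyclohex-2-en-1-yl 4-nitrobenzoate | C=C(C)[C@H]1CC=C(C)[C@H](OC(=O)c2ccc(cc2)[N+](=O)[O-])C1 | intermediate
4 | (1R,5S)-2-methyl-5-(prop-1-en-2-yl)cyclohex-2-en-1-ol (trans-carveol) | C=C(C)[C@H]1CC=C(C)[C@H](O)C1 | intermediate
5 | (1R,2R,4R,6S)-1-methyl-4-(prop-1-en-2-yl)-7-oxabicyclo[4.1.0]heptan-2-ol | C=C(C)[C@H]1C[C@@H]2O[C@]2(C)[C@H](O)C1 | intermediate
6 | tert-butyldimethyl{[(1S,2R,4S,6S)-1-methyl-4-(prop-1-en-2-yl)-7-oxabicyclo[4.1.0]heptan-2-yl]oxy}silane | C=C(C)[C@H]1C[C@@H]2O[C@]2(C)[C@H](O[Si](C)(C)C(C)(C)C)C1 | intermediate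
7 | (1S,2R,3R,5S)-3-[(tert-butyldimethylsilyl)oxy]-2-methyl-5-(prop-1-en-2-yl)cyclohexane-1,2-diol | C=C(C)[C@H]1C[C@H](O)[C@@](C)(O)[C@H](O[Si](C)(C)C(C)(C)C)C1 | intermediate (not isolated)
8 | (3R,5R)-5-[(tert-butyldimethylsilyl)oxy]-6-oxo-3-(prop-1-en-2-yl)heptanal | C=C(C)[C@@H](CC=O)C[C@@H](O[Si](C)(C)C(C)(C)C)C(C)=O | intermediate
9 | (2S,3R,5R)-3-[(tert-butyldimethylsilyl)oxy]-2-hydroxy-2-methyl-5-(prop-1-en-2-yl)cyclohexan-1-one | C=C(C)[C@@H]1C[C@@H](O[Si](C)(C)C(C)(C)C)[C@](C)(O)C(=O)C1 | intermediate
10 | (2S,3R,5R)-2,3-dihydroxy-2-methyl-5-(prop-1-en-2-yl)cyclohexan-1-one | C=C(C)[C@@H]1C[C@@H](O)[C@](C)(O)C(=O)C1 | intermediate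
11 | (1R,2S,5R)-2-hydroxy-2-methyl-3-oxo-5-(prop-1-en-2-yl)cyclohexyl methanesulfonate | C=C(C)[C@@H]1C[C@@H](OS(C)(=O)=O)[C@](C)(O)C(=O)C1 | intermediate (not isolated)
12 | (1S,4R,6S)-1-methyl-4-(prop-1-en-2-yl)-7-oxabicyclo[4.1.0]heptan-2-one | C=C(C)[C@@H]1C[C@@H]2O[C@]2(C)C(=O)C1 | intermediate
13 | sodium (1S,4R,6S)-1-methyl-4-(prop-1-en-2-yl)-7-oxabicyclo[4.1.0]hept-2-en-2-olate | C=C(C)[C@@H]1C[C@@H]2O[C@]2(C)C([O-])=C1.[Na+] | intermediate (not isolated)
14 | (1S,3S,4S,6S)-3-hydroxy-1-methyl-4-(prop-1-en-2-yl)-7-oxabicyclo[4.1.0]heptan-2-one | C=C(C)[C@@H]1C[C@@H]2O[C@]2(C)C(=O)[C@H]1O | intermediate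
15 | 3-methylbutanoyl chloride | CC(C)CC(=O)Cl | starting material
16 | (1S,3S,4S,6S)-1-methyl-2-oxo-4-(prop-1-en-2-yl)-7-oxabicyclo[4.1.0]heptan-3-yl 3-methylbutanoate | C=C(C)[C@@H]1C[C@@H]2O[C@]2(C)C(=O)[C@H]1OC(=O)CC(C)C | intermediate
17 | (1S,3S,4S,6S)-4-(3-hydroxyprop-1-en-2-yl)-1-methyl-2-oxo-7-oxabicyclo[4.1.0]heptan-3-yl 3-methylbutanoate | C=C(CO)[C@@H]1C[C@@H]2O[C@]2(C)C(=O)[C@H]1OC(=O)CC(C)C | intermediate
18 | (1S,3S,4S,6S)-1-methyl-2-oxo-4-(3-oxoprop-1-en-2-yl)-7-oxabicyclo[4.1.0]heptan-3-yl 3-methylbutanoate | C=C(C=O)[C@@H]1C[C@@H]2O[C@]2(C)C(=O)[C@H]1OC(=O)CC(C)C | intermediate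
19 | vinylmagnesium bromide | C=C[Mg]Br | starting material
20 | (1S,3S,4S,6S)-4-(3-hydroxypenta-1,4-dien-2-yl)-1-methyl-2-oxo-7-oxabicyclo[4.1.0]heptan-3-yl 3-methylbutanoate (both carbinol epimers) | C=CC(O)C(=C)[C@@H]1C[C@@H]2O[C@]2(C)C(=O)[C@H]1OC(=O)CC(C)C | intermediate
21 | (1S,3S,4S,6S)-1-methyl-2-oxo-4-(3-oxopenta-1,4-dien-2-yl)-7-oxabicyclo[4.1.0]heptan-3-yl 3-methylbutanoate | C=CC(=O)C(=C)[C@@H]1C[C@@H]2O[C@]2(C)C(=O)[C@H]1OC(=O)CC(C)C | intermediate
22 | 2-methylbut-3-en-2-ol | C=CC(C)(C)O | starting material
23 | 2-hydroperoxy-2-methylbut-3-ene | C=CC(C)(C)OO | intermediate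
24 | 3-[(2-methoxypropan-2-yl)peroxy]-3-methylbut-1-ene | C=CC(C)(C)OOC(C)(C)OC | intermediate
25 | (1S,3S,4S,6S)-4-{(4E)-6-[(2-methoxypropan-2-yl)peroxy]-6-methyl-3-oxohepta-1,4-dien-2-yl}-1-methyl-2-oxo-7-oxabicyclo[4.1.0]heptan-3-yl 3-methylbutanoate | C=C(C(=O)/C=C/C(C)(C)OOC(C)(C)OC)[C@@H]1C[C@@H]2O[C@]2(C)C(=O)[C@H]1OC(=O)CC(C)C | intermediate
26 | (1S,3S,4S,6S)-4-[(4E)-6-hydroperoxy-6-methyl-3-oxohepta-1,4-dien-2-yl]-1-methyl-2-oxo-7-oxabicyclo[4.1.0]heptan-3-yl 3-methylbutanoate (CNP0241468.1) | C=C(C(=O)/C=C/C(C)(C)OO)[C@@H]1C[C@@H]2O[C@]2(C)C(=O)[C@H]1OC(=O)CC(C)C | target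

## Step count and least certain steps

Total step count: 19. Longest linear sequence: 17 steps (steps 1 to 15, 18 and 19, from 1). The peroxy olefin 24 takes two further steps (16 and 17) from 22.

**Step 7 (key step).** The most likely failure is insufficient diastereoselection at C2, if the chair with axial silyloxy group and the alternative with axial isopropenyl group lie close in energy. Base-induced epimerisation at C3 or intramolecular aldol closure may accompany it. The fallback forms the same C1–C2 bond by radical rather than polar umpolung. It sets out from 8, which is treated with SmI2 (divalent samarium) in THF/tBuOH at −78 °C. The aldehyde ketyl adds to the ketone in a chelated pinacol cyclisation, which is known to give the cis-diol anti to an adjacent alkoxy group: (1R,2R,3R,5S)-3-[(tert-butyldimethylsilyl)oxy]-2-methyl-5-(prop-1-en-2-yl)cyclohexane-1,2-diol F1. Oxidation of its secondary hydroxyl with Dess–Martin periodinane returns to the route at 9.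

**Step 10.** Attack of the oxidant on the wrong face of the enolate is the main risk, because the C2 methyl group lies on the face that the C5 substituent leaves open. Opening of the epoxide by the enolate is a second risk. The fallback replaces kinetic face control by a stereospecific inversion. It sets out from 12. If the hydroxylation gives the cis alcohol (1S,3R,4S,6S)-3-hydroxy-1-methyl-4-(prop-1-en-2-yl)-7-oxabicyclo[4.1.0]heptan-2-one F2, this is esterified under Mitsunobu conditions with 3-methylbutanoic acid, PPh3 and DIAD. That inverts C6 and installs the ester in one operation, returning to the route at 16.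

**Step 12.** Low conversion, competing oxidation at the C5 methine or at C6, and over-oxidation are to be expected from selenium dioxide on a polyfunctional substrate. The fallback uses an electrophilic chlorine ene reaction. It sets out from 16. Ca(OCl)2 with solid CO2 in CH2Cl2/H2O should give the allylic chloride (1S,3S,4S,6S)-4-(3-chloroprop-1-en-2-yl)-1-methyl-2-oxo-7-oxabicyclo[4.1.0]heptan-3-yl 3-methylbutanoate F3. Oxidation of F3 with trimethylamine N-oxide in DMSO returns to the route at 18.

**Step 14.** Competing addition to the ring ketone or the ester, or deprotonation at C6, would erode the yield. The fallback reverses the polarity at C8 and uses a palladium-catalysed acylation that ignores ketones and esters. It sets out from 18, proceeds as follows and returns to the route at 21: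
- Pinnick oxidation (NaClO2, NaH2PO4, 2-methylbut-2-ene) gives 2-[(1S,3S,4S,6S)-6-methyl-4-(3-methylbutanoyloxy)-5-oxo-7-oxabicyclo[4.1.0]heptan-3-yl]prop-2-enoic acid F4.
- 1-Chloro-N,N,2-trimethylprop-1-en-1-amine converts F4 under neutral conditions into the acid chloride 2-[(1S,3S,4S,6S)-6-methyl-4-(3-methylbutanoyloxy)-5-oxo-7-oxabicyclo[4.1.0]heptan-3-yl]prop-2-enoyl chloride F5.
- Stille coupling of F5 with tributyl(vinyl)stannane under Pd(PPh3)4 (zerovalent palladium) gives 21.

**Step 18.** Decomposition of the ruthenium carbene by the peroxide, slow turnover at the quaternary allylic carbon and oligomerisation of the vinyl ketone are the likely failures. The fallback introduces the O–O bond last, by a singlet-oxygen ene reaction, and never exposes a peroxide to a metal. It sets out from 18, proceeds as follows and returns to the route at 26, bypassing steps 14 to 19: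
- Allylboronic acid pinacol ester adds to the aldehyde only and gives the homoallylic alcohol (1S,3S,4S,6S)-4-(3-hydroxyhexa-1,5-dien-2-yl)-1-methyl-2-oxo-7-oxabicyclo[4.1.0]heptan-3-yl 3-methylbutanoate F6.
- Cross-metathesis of F6 with 2-methylbut-2-ene under RuCl2(H2IMes)(PCy3)(=CHPh) (second-generation Grubbs catalyst) gives the prenyl carbinol (1S,3S,4S,6S)-4-(3-hydroxy-6-methylhepta-1,5-dien-2-yl)-1-methyl-2-oxo-7-oxabicyclo[4.1.0]heptan-3-yl 3-methylbutanoate F7.
- Dess–Martin oxidation of F7 gives the β,γ-unsaturated ketone (1S,3S,4S,6S)-1-methyl-4-(6-methyl-3-oxohepta-1,5-dien-2-yl)-2-oxo-7-oxabicyclo[4.1.0]heptan-3-yl 3-methylbutanoate F8.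
- Schenck ene reaction of F8 (O2, tetraphenylporphyrin, visible light, CH2Cl2, 0 °C) should place the hydroperoxide on C11 with shift of the double bond into conjugation, giving 26. The regioisomeric secondary hydroperoxide is the expected by-product.

## Further compounds

F1 | step 7 | (1R,2R,3R,5S)-3-[(tert-butyldimethylsilyl)oxy]-2-methyl-5-(prop-1-en-2-yl)cyclohexane-1,2-diol | C=C(C)[C@@H]1C[C@@H](O[Si](C)(C)C(C)(C)C)[C@](C)(O)[C@H](O)C1
F2 | step 10 | (1S,3R,4S,6S)-3-hydroxy-1-methyl-4-(prop-1-en-2-yl)-7-oxabicyclo[4.1.0]heptan-2-one | C=C(C)[C@@H]1C[C@@H]2O[C@]2(C)C(=O)[C@@H]1O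
F3 | step 12 | (1S,3S,4S,6S)-4-(3-chloroprop-1-en-2-yl)-1-methyl-2-oxo-7-oxabicyclo[4.1.0]heptan-3-yl 3-methylbutanoate | C=C(CCl)[C@@H]1C[C@@H]2O[C@]2(C)C(=O)[C@H]1OC(=O)CC(C)C
F4 | step 14 | 2-[(1S,3S,4S,6S)-6-methyl-4-(3-methylbutanoyloxy)-5-oxo-7-oxabicyclo[4.1.0]heptan-3-yl]prop-2-enoic acid | C=C(C(=O)O)[C@@H]1C[C@@H]2O[C@]2(C)C(=O)[C@H]1OC(=O)CC(C)C
F5 | step 14 | 2-[(1S,3S,4S,6S)-6-methyl-4-(3-methylbutanoyloxy)-5-oxo-7-oxabicyclo[4.1.0]heptan-3-yl]prop-2-enoyl chloride | C=C(C(=O)Cl)[C@@H]1C[C@@H]2O[C@]2(C)C(=O)[C@H]1OC(=O)CC(C)C
F6 | step 18 | (1S,3S,4S,6S)-4-(3-hydroxyhexa-1,5-dien-2-yl)-1-methyl-2-oxo-7-oxabicyclo[4.1.0]heptan-3-yl 3-methylbutanoate (both carbinol epimers) | C=CCC(O)C(=C)[C@@H]1C[C@@H]2O[C@]2(C)C(=O)[C@H]1OC(=O)CC(C)C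
F7 | step 18 | (1S,3S,4S,6S)-4-(3-hydroxy-6-methylhepta-1,5-dien-2-yl)-1-methyl-2-oxo-7-oxabicyclo[4.1.0]heptan-3-yl 3-methylbutanoate (both carbinol epimers) | CC(C)=CCC(O)C(=C)[C@@H]1C[C@@H]2O[C@]2(C)C(=O)[C@H]1OC(=O)CC(C)C
F8 | step 18 | (1S,3S,4S,6S)-1-methyl-4-(6-methyl-3-oxohepta-1,5-dien-2-yl)-2-oxo-7-oxabicyclo[4.1.0]heptan-3-yl 3-methylbutanoate | CC(C)=CCC(=O)C(=C)[C@@H]1C[C@@H]2O[C@]2(C)C(=O)[C@H]1OC(=O)CC(C)C
A1 | alternative 1 | (1S,3S,4R,6S)-1-methyl-2-oxo-4-{1-[(trifluoromethanesulfonyl)oxy]ethenyl}-7-oxabicyclo[4.1.0]heptan-3-yl 3-methylbutanoate (C7 enol triflate) | C=C(OS(=O)(=O)C(F)(F)F)[C@@H]1C[C@@H]2O[C@]2(C)C(=O)[C@H]1OC(=O)CC(C)C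
A2 | alternative 1 | tributyl{(1E)-3-[(2-methoxypropan-2-yl)peroxy]-3-methylbut-1-en-1-yl}stannane | CCCC[Sn](CCCC)(CCCC)/C=C/C(C)(C)OOC(C)(C)OC
A3 | alternative 1 | carbon monoxide | [C-]#[O+]
A4 | alternative 1 | peroxyketal-protected target (same structure as 25) | C=C(C(=O)/C=C/C(C)(C)OOC(C)(C)OC)[C@@H]1C[C@@H]2O[C@]2(C)C(=O)[C@H]1OC(=O)CC(C)C
A5 | alternative 2 | 5-[(tert-butyldimethylsilyl)oxy]-4-methyl-6-[(triethylsilyl)oxy]cyclohex-3-ene-1-carboxylic acid (carboxyl cis to the 5-silyloxy and trans to the 6-silyloxy group) | O=C(O)[C@@H]1CC=C(C)[C@H](O[Si](C)(C)C(C)(C)C)[C@H]1O[Si](CC)(CC)CC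
A6 | alternative 2 | 3-[(tert-butyldimethylsilyl)oxy]-4-iodo-4-methyl-2-[(triethylsilyl)oxy]-6-oxabicyclo[3.2.1]octan-7-one (bridged iodolactone, lactone oxygen on C3, iodine on C2 of the target numbering) | O=C3[C@@H]1C[C@H](O3)[C@@](C)(I)[C@H](O[Si](C)(C)C(C)(C)C)[C@H]1O[Si](CC)(CC)CC
A7 | alternative 3 | isoprene (2-methylbuta-1,3-diene) | C=CC(C)=C
A8 | alternative 3 | 3-[(2E)-3-(3-methylbutanoyloxy)prop-2-enoyl]-1,3-oxazolidin-2-one | O=C1OCCN1C(=O)/C=C/OC(=O)CC(C)C
A9 | alternative 3 | trans-4-methyl-6-(2-oxo-1,3-oxazolidine-3-carbonyl)cyclohex-3-en-1-yl 3-methylbutanoate | O=C1OCCN1C(=O)[C@@H]2CC=C(C)C[C@H]2OC(=O)CC(C)C
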